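In lignan numbering, the C1–C2 edge belongs to both ring A and ring B, and C2 is flanked by the C7' methine and by oxygenated C3. The route exploits this by forging C1–C2 and C3–C4 together in an intramolecular Diels–Alder reaction of a 2-pyrone with a tethered alkynylboronate, after which CO2 loss aromatises. One heating therefore closes ring B, builds ring A and leaves boron, the stand-in for the C3 oxygen, at the most hindered arene position. The precursor is an open chain. A 3-benzyloxy-4-methoxy-2-pyrone, already holding the C4 and C5 oxygens, is linked from its C6 through C7–C8–C8'–C7' to the boron-capped alkyne. Its stereotriad comes from cleavage of an enantiopure cyclohexanone.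

Key step: step 17

Assumption: the sense of induction known for cyclohexene oxide with the diamine of step 5 (giving the R allylic alcohol) is taken to hold for epoxide 5; if it were reversed, the enantiomeric diamine would be used.

Step 1
Reactants: 1 cis-1,2,3,6-tetrahydrophthalic anhydride
Product: 2 cis-cyclohex-4-ene-1,2-diyldimethanol (meso)
Conditions: LiAlH4, THF, 0 °C to reflux; H2O
Reagents that add atoms: none
Why: Hydride reduction of a cyclic anhydride with excess LiAlH4 takes both carbonyl groups to primary alcohols and leaves the isolated alkene and the two cis ring stereocentres untouched.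

Step 2
Reactants: 2 meso diol
Product: 3 cis-cyclohex-4-ene-1,2-diylbis(methylene) dimethanesulfonate (meso)
Conditions: MsCl, Et3N, CH2Cl2, −10 to 0 °C
Reagents that add atoms: methanesulfonyl chloride, CS(=O)(=O)Cl
Why: Standard sulfonylation of primary alcohols, in which excess MsCl at low temperature caps both hydroxyls before a monomesylate can close to the bicyclic tetrahydrofuran.

Step 3
Reactants: 3 meso dimesylate
Product: 4 cis-4,5-dimethylcyclohex-1-ene (meso)
Conditions: LiAlH4, THF, reflux; H2O; distillation
Reagents that add atoms: none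
Why: SN2 hydride displacement of two primary mesylates (reductive deoxygenation) turns both arms into methyl groups without touching the ring stereocentres, so the cis relationship of the future C8 and C8' methyls is kept.

Step 4
Reactants: 4 cis-4,5-dimethylcyclohexene
Product: 5 cis-4,5-dimethylcyclohexene oxide with the oxygen anti to both methyl groups (meso)
Conditions: mCPBA, CH2Cl2, 0 °C to rt; chromatography
Reagents that add atoms: mCPBA, O=C(OO)c1cccc(Cl)c1
Why: Prilezhaev epoxidation, in which the pseudoaxial homoallylic methyl of the half-chair shields one face so the peracid should attack mainly anti to the methyls, and any syn epoxide is removed here because it would erode the enantiomeric purity of enone 7.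

Step 5
Reactants: 5 meso anti epoxide
Product: 6 (1R,4R,5R)-4,5-dimethylcyclohex-2-en-1-ol
Conditions: (1S,3R,4R)-3-(pyrrolidin-1-ylmethyl)-2-azabicyclo[2.2.1]heptane (5 mol %), LiN(iPr)2 (2 equiv), DBU (5 equiv), THF, 0 °C to rt; H2O
Reagents that add atoms: none
Why: Enantioselective desymmetrisation of a meso epoxide by chiral lithium amide-induced syn β-elimination (epoxide to allylic alcohol rearrangement), in which the chiral amide, regenerated by LiN(iPr)2, removes one of the two enantiotopic protons syn to oxygen, the surviving C–O carbon keeps its configuration as C1 (R), and the two methyl-bearing carbons thereby become C4 (R) and C5 (R).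

Step 6
Reactants: 6 allylic alcohol
Product: 7 (4R,5R)-4,5-dimethylcyclohex-2-en-1-one
Conditions: activated MnO2, CH2Cl2, rt
Reagents that add atoms: none
Why: Allylic alcohol oxidation with MnO2 is neutral, so the γ-stereocentre C4 is not epimerised and the alkene does not move.

Step 7
Reactants: 8 4-bromo-2-methoxyphenol
Product: 9 1-(benzyloxy)-4-bromo-2-methoxybenzene
Conditions: BnBr, K2CO3, acetone, reflux
Reagents that add atoms: benzyl bromide, BrCc1ccccc1
Why: Williamson ether synthesis on a phenol gives a protecting group that tolerates organometallic, oxidative and thermal steps and leaves in the final hydrogenolysis.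

Step 8
Reactants: 9 aryl bromide; 7 enone
Product: 11 {[(3S,4R,5R)-3-[4-(benzyloxy)-3-methoxyphenyl]-4,5-dimethylcyclohex-1-en-1-yl]oxy}trimethylsilane, via arylmagnesium bromide 10 (not isolated)
Conditions: 9, Mg, THF, reflux; then CuBr·SMe2 (10 mol %), DMPU, Me3SiCl, 7, THF, −78 to −30 °C; Et3N, pentane, cold aq NaHCO3
Reagents that add atoms: chlorotrimethylsilane, C[Si](C)(C)Cl; magnesium, [Mg] (held only in 10)
Why: Copper-catalysed, Me3SiCl-accelerated conjugate addition of an aryl Grignard reagent, in which axial attack on the half-chair with the C4 methyl pseudoaxial and the C5 methyl equatorial brings the aryl group in anti to both methyls, so 1,2- and 1,3-induction reinforce each other in setting C3 (the future C7'), and silylation locks the enolate regiospecifically as the C1=C2 enol ether.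

Step 9
Reactants: 11 silyl enol ether
Product: 13 methyl (3R,4R,5R)-5-[4-(benzyloxy)-3-methoxyphenyl]-3,4-dimethyl-6-oxohexanoate, via aldehyde acid 12 (not isolated)
Conditions: O3, CH2Cl2–MeOH, Sudan Red 7B, −78 °C; Me2S, −78 °C to rt; evaporate; Me3SiCHN2, PhMe–MeOH, 0 °C; used without chromatography
Reagents that add atoms: ozone, [O-][O+]=O; (trimethylsilyl)diazomethane, C[Si](C)(C)C=[N+]=[N-]
Why: Ozonolysis of a silyl enol ether with reductive work-up, in which the enol ether double bond is consumed far faster than the alkoxyarene or the benzyl ether (dye end point), C2 emerges as the aldehyde and C1 as a silyl ester that methanol cleaves, and base-free esterification of the crude acid avoids epimerisation of the α-aryl aldehyde centre.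

Step 10
Reactants: 13 aldehyde ester
Product: 14 methyl (3R,4R,5S)-5-[4-(benzyloxy)-3-methoxyphenyl]-3,4-dimethylhept-6-ynoate
Conditions: Me3SiCHN2, n-BuLi, THF, −78 °C; add 13; −78 to 0 °C; H2O
Reagents that add atoms: (trimethylsilyl)diazomethane, C[Si](C)(C)C=[N+]=[N-]
Why: Colvin rearrangement, in which lithiated Me3SiCHN2 adds irreversibly to the aldehyde at −78 °C much faster than to the ester, Peterson-type loss of Me3SiOLi and then of N2 gives an alkylidene carbene whose 1,2-hydrogen shift yields the terminal alkyne, and since only aldehyde that has not been enolised can be converted the alkyne keeps the C7' configuration (the descriptor changes by priority only).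

Step 11
Reactants: 15 methyl acetoacetate
Product: 16 methyl 2-diazo-3-oxobutanoate
Conditions: 4-AcNHC6H4SO2N3, Et3N, MeCN, 0 °C to rt
Reagents that add atoms: 4-acetamidobenzenesulfonyl azide, CC(=O)Nc1ccc(cc1)S(=O)(=O)N=[N+]=[N-]
Why: Regitz diazo transfer to an active methylene compound is routine and gives a stabilised, easily handled diazo ester.

Step 12
Reactants: 16 diazo keto ester
Product: 17 methyl 2-(benzyloxy)-3-oxobutanoate (racemic and configurationally labile)
Conditions: BnOH, Rh2(OAc)4 (1 mol %), PhMe, 80 °C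
Reagents that add atoms: benzyl alcohol, OCc1ccccc1
Why: Rhodium carbenoid O–H insertion of an α-diazo-β-keto ester into an alcohol is an established route to α-alkoxy-β-keto esters, and the oxygen placed here ends as the C4 phenol so that no arene lithiation next to benzyl ethers and the C7' methine is needed after the key step.

Step 13
Reactants: 17 benzyloxy keto ester; 14 alkyne ester
Product: 19 methyl (7R,8R,9S)-2-(benzyloxy)-9-[4-(benzyloxy)-3-methoxyphenyl]-7,8-dimethyl-3,5-dioxoundec-10-ynoate, via dilithium dianion 18 (not isolated)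
Conditions: 17 (3 equiv), LiN(iPr)2 (6 equiv), THF, −78 to 0 °C; add 14, −78 to 0 °C; aq HCl
Reagents that add atoms: lithium diisopropylamide, [Li]N(C(C)C)C(C)C (lithium held only in 18)
Why: Claisen-type γ-acylation of a β-keto ester dianion by a methyl ester, in which the terminal carbanion of 18 is the most nucleophilic site, excess dianion absorbs the acidic alkyne and product protons, and the alkyne sits as its acetylide so that the propargylic C7' hydrogen is not removed.

Step 14
Reactants: 19 3,5-dioxo ester
Product: 20 3-(benzyloxy)-6-{(2R,3R,4S)-4-[4-(benzyloxy)-3-methoxyphenyl]-2,3-dimethylhex-5-yn-1-yl}-4-hydroxy-2H-pyran-2-one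
Conditions: DBU (1 equiv), PhMe, rt to 50 °C; aq HCl wash
Reagents that add atoms: none
Why: Base-induced enol lactonisation of a 3,5-dioxo ester to the 4-hydroxy-2-pyrone with loss of methanol, in which one equivalent of amidine is fully buffered by the acidic tricarbonyl and the still more acidic product so that no free base remains to isomerise the benzylic alkyne to an allene.

Step 15
Reactants: 20 hydroxypyrone
Product: 21 3-(benzyloxy)-6-{(2R,3R,4S)-4-[4-(benzyloxy)-3-methoxyphenyl]-2,3-dimethylhex-5-yn-1-yl}-4-methoxy-2H-pyran-2-one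
Conditions: Me2SO4, K2CO3, acetone, rt
Reagents that add atoms: dimethyl sulfate, COS(=O)(=O)OC
Why: O-alkylation of the vinylogous acid with a hard methylating agent under carbonate–acetone conditions is the usual way to 4-methoxy-2-pyrones in preference to the 2-methoxy-4-pyrone isomer, and the carbonate is too weak to touch C7'.

Step 16
Reactants: 21 terminal alkyne pyrone
Product: 22 3-(benzyloxy)-6-{(2R,3R,4R)-4-[4-(benzyloxy)-3-methoxyphenyl]-2,3-dimethyl-6-(4,4,5,5-tetramethyl-1,3,2-dioxaborolan-2-yl)hex-5-yn-1-yl}-4-methoxy-2H-pyran-2-one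
Conditions: HBpin (2 equiv), [N(2-iPr2P-4-MeC6H3)2]Ir(C8H14) (1 mol %, C8H14 = cyclooctene), PhMe, rt to 60 °C; evaporate, filter through dry Celite under N2
Reagents that add atoms: pinacolborane, [H]B1OC(C)(C)C(C)(C)O1
Why: Catalytic dehydrogenative C(sp)–H borylation of a terminal alkyne, in which the iridium amido-pincer complex exchanges the alkyne hydrogen for Bpin with loss of H2 under neutral conditions, sparing the acidic pyrone CH2, the propargylic C7' centre (same spatial arrangement, descriptor changed by priority only) and both benzyl ethers, which acetylide chemistry would not.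

Step 17
Reactants: 22 pyrone alkynylboronate
Product: 24 (7'R,8R,8'R)-4,4'-bis(benzyloxy)-3',5-dimethoxy-3-(4,4,5,5-tetramethyl-1,3,2-dioxaborolan-2-yl)-2,7'-cyclolignan, via bridged lactone cycloadduct 23 (not isolated)
Conditions: o-dichlorobenzene (dry, degassed, high dilution), BHT (cat), sealed vessel, 180–200 °C
Reagents that add atoms: none
Why: This is a thermal type 1 intramolecular [4+2] cycloaddition in which pyrone C6 bonds to the inner alkyne carbon (C1–C2) and pyrone C3 to the boron-bearing carbon (C3–C4) to give bridged lactone 23, which expels CO2 by retro-[4+2] and aromatises irreversibly. The closest known reactions are the intermolecular Diels–Alder/decarboxylation of 2-pyrones with alkynylboronates and the intramolecular pyrone–alkyne benzannulation. Ring B closes in the fused mode as the six-membered ring defined by the four-atom tether C7–C8–C8'–C7', and ring A arises from the four diene carbons of the pyrone plus the two alkyne carbons once the CO2 bridge has left. No lasting stereocentre is formed, because the two bridgehead centres of 23 vanish on aromatisation so the facial course does not matter, and C7', C8' and C8 are spectators under neutral aprotic conditions. The only selectivity needed is regiochemical and the tether length enforces it, putting boron at C3 beside C7' and the benzyloxy-bearing carbon at C4. Dilution, dryness and a radical inhibitor guard against intermolecular addition, protodeboronation and benzylic autoxidation.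

Step 18
Reactants: 24 arylboronate
Product: 25 (7'R,8R,8'R)-4,4'-bis(benzyloxy)-3',5-dimethoxy-2,7'-cyclolignan-3-ol
Conditions: H2O2 (30 % aq), NaOH, THF–H2O, 0 °C
Reagents that add atoms: hydrogen peroxide, OO
Why: Oxidation of an arylboronic ester with basic hydrogen peroxide proceeds by hydroperoxide addition to boron and 1,2-aryl shift from boron to oxygen, so the hydroxyl appears exactly at C3 whatever the crowding.

Step 19
Reactants: 25 C3 phenol
Product: 26 (7'R,8R,8'R)-4,4'-bis(benzyloxy)-3,3',5-trimethoxy-2,7'-cyclolignan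
Conditions: MeI, K2CO3, DMF, rt to 40 °C
Reagents that add atoms: iodomethane, CI
Why: Williamson methylation of the hindered C3 phenoxide with a small electrophile in a dipolar aprotic solvent, all other oxygens being already capped.

Step 20
Reactants: 26 dibenzyl ether
Product: 27 (−)-(7'R,8R,8'R)-4,4'-dihydroxy-3,3',5-trimethoxy-2,7'-cyclolignan
Conditions: H2 (1 atm), Pd/C, EtOAc–MeOH, rt
Reagents that add atoms: none
Why: Catalytic hydrogenolysis cleaves both aryl benzyl ethers at once and leaves the methyl ethers, the C7' diarylmethine and the three stereocentres unchanged, giving the target.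

Compound list
1 | cis-1,2,3,6-tetrahydrophthalic anhydride (meso) | O=C1OC(=O)[C@@H]2CC=CC[C@H]12 | starting material
2 | cis-cyclohex-4-ene-1,2-diyldimethanol (meso) | OC[C@H]1CC=CC[C@H]1CO | intermediate
3 | cis-cyclohex-4-ene-1,2-diylbis(methylene) dimethanesulfonate (meso) | CS(=O)(=O)OC[C@H]1CC=CC[C@H]1COS(C)(=O)=O | intermediate
4 | cis-4,5-dimethylcyclohex-1-ene (meso) | C[C@H]1CC=CC[C@H]1C | intermediate
5 | cis-4,5-dimethylcyclohexene oxide, oxygen anti to both methyls (meso 3,4-dimethyl-7-oxabicyclo[4.1.0]heptane) | C[C@H]1C[C@@H]2O[C@@H]2C[C@H]1C | intermediate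
6 | (1R,4R,5R)-4,5-dimethylcyclohex-2-en-1-ol (hydroxyl trans to the two cis methyls) | O[C@H]1C=C[C@H](C)[C@H](C)C1 | intermediate
7 | (4R,5R)-4,5-dimethylcyclohex-2-en-1-one | O=C1C=C[C@H](C)[C@H](C)C1 | intermediate
8 | 4-bromo-2-methoxyphenol | COc1cc(Br)ccc1O | starting material
9 | 1-(benzyloxy)-4-bromo-2-methoxybenzene | COc1cc(Br)ccc1OCc1ccccc1 | intermediate
10 | [4-(benzyloxy)-3-methoxyphenyl]magnesium bromide | COc1cc([Mg]Br)ccc1OCc1ccccc1 | intermediate
11 | {[(3S,4R,5R)-3-[4-(benzyloxy)-3-methoxyphenyl]-4,5-dimethylcyclohex-1-en-1-yl]oxy}trimethylsilane (aryl trans to both methyls) | C[Si](C)(C)OC1=C[C@@H](c2ccc(OCc3ccccc3)c(OC)c2)[C@H](C)[C@H](C)C1 | intermediate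
12 | (3R,4R,5R)-5-[4-(benzyloxy)-3-methoxyphenyl]-3,4-dimethyl-6-oxohexanoic acid | O=C[C@@H](c1ccc(OCc2ccccc2)c(OC)c1)[C@H](C)[C@H](C)CC(=O)O | intermediate
13 | methyl (3R,4R,5R)-5-[4-(benzyloxy)-3-methoxyphenyl]-3,4-dimethyl-6-oxohexanoate | O=C[C@@H](c1ccc(OCc2ccccc2)c(OC)c1)[C@H](C)[C@H](C)CC(=O)OC | intermediate
14 | methyl (3R,4R,5S)-5-[4-(benzyloxy)-3-methoxyphenyl]-3,4-dimethylhept-6-ynoate | C#C[C@@H](c1ccc(OCc2ccccc2)c(OC)c1)[C@H](C)[C@H](C)CC(=O)OC | intermediate
15 | methyl acetoacetate | COC(=O)CC(C)=O | starting material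
16 | methyl 2-diazo-3-oxobutanoate | COC(=O)C(=[N+]=[N-])C(C)=O | intermediate
17 | methyl 2-(benzyloxy)-3-oxobutanoate (racemic, labile centre) | COC(=O)C(OCc1ccccc1)C(C)=O | intermediate
18 | dilithium dianion of 17 | [Li+].[Li+].C=C([O-])C(OCc1ccccc1)=C([O-])OC | intermediate
19 | methyl (7R,8R,9S)-2-(benzyloxy)-9-[4-(benzyloxy)-3-methoxyphenyl]-7,8-dimethyl-3,5-dioxoundec-10-ynoate (C2 epimers and enol forms) | C#C[C@@H](c1ccc(OCc2ccccc2)c(OC)c1)[C@H](C)[C@H](C)CC(=O)CC(=O)C(OCc1ccccc1)C(=O)OC | intermediate
20 | 3-(benzyloxy)-6-{(2R,3R,4S)-4-[4-(benzyloxy)-3-methoxyphenyl]-2,3-dimethylhex-5-yn-1-yl}-4-hydroxy-2H-pyran-2-one | C#C[C@@H](c1ccc(OCc2ccccc2)c(OC)c1)[C@H](C)[C@H](C)CC1=CC(O)=C(OCc2ccccc2)C(=O)O1 | intermediate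
21 | 3-(benzyloxy)-6-{(2R,3R,4S)-4-[4-(benzyloxy)-3-methoxyphenyl]-2,3-dimethylhex-5-yn-1-yl}-4-methoxy-2H-pyran-2-one | C#C[C@@H](c1ccc(OCc2ccccc2)c(OC)c1)[C@H](C)[C@H](C)CC1=CC(OC)=C(OCc2ccccc2)C(=O)O1 | intermediate
22 | 3-(benzyloxy)-6-{(2R,3R,4R)-4-[4-(benzyloxy)-3-methoxyphenyl]-2,3-dimethyl-6-(4,4,5,5-tetramethyl-1,3,2-dioxaborolan-2-yl)hex-5-yn-1-yl}-4-methoxy-2H-pyran-2-one | COc1cc([C@H](C#CB2OC(C)(C)C(C)(C)O2)[C@H](C)[C@H](C)CC2=CC(OC)=C(OCc3ccccc3)C(=O)O2)ccc1OCc1ccccc1 | intermediate
23 | bridged 2-oxabicyclo[2.2.2]octa-5,7-dien-3-one cycloadduct fused to ring B (either bridgehead facial isomer; both lead to 24) | COc1cc([C@@H]2C3=C(B4OC(C)(C)C(C)(C)O4)C4(OCc5ccccc5)C(=O)OC3(C[C@@H](C)[C@H]2C)C=C4OC)ccc1OCc1ccccc1 | intermediate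
24 | (7'R,8R,8'R)-4,4'-bis(benzyloxy)-3',5-dimethoxy-3-(4,4,5,5-tetramethyl-1,3,2-dioxaborolan-2-yl)-2,7'-cyclolignan | COc1cc([C@@H]2c3c(cc(OC)c(OCc4ccccc4)c3B5OC(C)(C)C(C)(C)O5)C[C@@H](C)[C@H]2C)ccc1OCc1ccccc1 | intermediate
25 | (7'R,8R,8'R)-4,4'-bis(benzyloxy)-3',5-dimethoxy-2,7'-cyclolignan-3-ol | COc1cc([C@@H]2c3c(cc(OC)c(OCc4ccccc4)c3O)C[C@@H](C)[C@H]2C)ccc1OCc1ccccc1 | intermediate
26 | (7'R,8R,8'R)-4,4'-bis(benzyloxy)-3,3',5-trimethoxy-2,7'-cyclolignan | COc1cc([C@@H]2c3c(cc(OC)c(OCc4ccccc4)c3OC)C[C@@H](C)[C@H]2C)ccc1OCc1ccccc1 | intermediate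
27 | (−)-(7'R,8R,8'R)-4,4'-dihydroxy-3,3',5-trimethoxy-2,7'-cyclolignan | COc1cc([C@@H]2c3c(cc(OC)c(O)c3OC)C[C@@H](C)[C@H]2C)ccc1O | target

Total step count: 20. Longest linear sequence: 17 (steps 1–6, 8–10 and 13–20). Steps 7, 11 and 12 are side branches.

Steps most likely to fail

Step 17. The cycloaddition may be too slow. A donor-substituted pyrone has to meet an alkyne whose boron-bearing carbon must bond to the benzyloxy-bearing pyrone carbon. Prolonged heating could then bring protodeboronation or breakdown of the pyrone.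
- The fallback uses a smaller and far more electron-poor boron group, so the dienophile is activated and the temperature need not be raised.
- It sets out from 22. KHF2 in MeOH–H2O gives the potassium alkynyltrifluoroborate F1.
- BF3·OEt2 in CH2Cl2 at rt to 40 °C abstracts fluoride and releases the alkynyldifluoroborane F2. Its boron can also bind the neighbouring pyrone oxygens.
- Cycloaddition through the bridged difluoroboryl cycloadduct F3 and loss of CO2 lead to the aryldifluoroborane F4.
- F4 is oxidised in the same flask with H2O2–NaOH to phenol 25, where the route is rejoined.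

Step 16. Several processes could compete with C–H exchange:
- hydride transfer to the pyrone;
- hydroboration of the alkyne;
- inhibition of the catalyst by the pyrone oxygens;
- hydrolysis of the C(sp)–B bond during isolation.

The fallback replaces boron with a halogen as the C3 placeholder.
- It sets out from 21. NBS with AgNO3 (cat) in acetone gives the 1-bromoalkyne F5.
- Heating as in step 17 leads through the bridged bromo cycloadduct F6 to the C3 aryl bromide F7.
- Ullmann-type methoxylation (NaOMe, CuBr cat, DMF–MeOH, 110 °C) converts F7 directly into 26, where the route is rejoined.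

Step 10. The lithiated diazo reagent may enolise the α-aryl aldehyde. That would cost conversion and return epimerised aldehyde. It may also attack the ester. The fallback is a non-basic olefination first, with the organolithium used only on a carboxylate.
- It sets out from 13. Ramirez olefination (CBr4, PPh3, CH2Cl2, 0 °C) gives the dibromoalkene ester F8.
- LiOH in THF–H2O gives the dibromoalkene acid F9.
- n-BuLi (3 equiv, THF, −78 °C), the second stage of the Corey–Fuchs sequence, gives the alkynoic acid F10. The carboxylate shields the acyl carbon during this operation.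
- 1,1'-Carbonyldiimidazole gives the acylimidazole F11.
- F11 acylates dianion 18 and returns to the route at 19.

Further compounds
F1 | step 17 | potassium trifluoroborate analogue of 22 (BF3K in place of Bpin) | COc1cc([C@H](C#C[B-](F)(F)F)[C@H](C)[C@H](C)CC2=CC(OC)=C(OCc3ccccc3)C(=O)O2)ccc1OCc1ccccc1.[K+]
F2 | step 17 | alkynyldifluoroborane analogue of 22 (BF2 in place of Bpin) | COc1cc([C@H](C#CB(F)F)[C@H](C)[C@H](C)CC2=CC(OC)=C(OCc3ccccc3)C(=O)O2)ccc1OCc1ccccc1
F3 | step 17 | bridged cycloadduct, difluoroboryl analogue of 23 | COc1cc([C@@H]2C3=C(B(F)F)C4(OCc5ccccc5)C(=O)OC3(C[C@@H](C)[C@H]2C)C=C4OC)ccc1OCc1ccccc1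
F4 | step 17 | (7'R,8R,8'R)-4,4'-bis(benzyloxy)-3-(difluoroboryl)-3',5-dimethoxy-2,7'-cyclolignan | COc1cc([C@@H]2c3c(cc(OC)c(OCc4ccccc4)c3B(F)F)C[C@@H](C)[C@H]2C)ccc1OCc1ccccc1
F5 | step 16 | 1-bromoalkyne derived from 21 (C≡C–Br) | COc1cc([C@H](C#CBr)[C@H](C)[C@H](C)CC2=CC(OC)=C(OCc3ccccc3)C(=O)O2)ccc1OCc1ccccc1
F6 | step 16 | bridged cycloadduct, bromo analogue of 23 | COc1cc([C@@H]2C3=C(Br)C4(OCc5ccccc5)C(=O)OC3(C[C@@H](C)[C@H]2C)C=C4OC)ccc1OCc1ccccc1
F7 | step 16 | (7'R,8R,8'R)-4,4'-bis(benzyloxy)-3-bromo-3',5-dimethoxy-2,7'-cyclolignan | COc1cc([C@@H]2c3c(cc(OC)c(OCc4ccccc4)c3Br)C[C@@H](C)[C@H]2C)ccc1OCc1ccccc1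
F8 | step 10 | methyl (3R,4R,5S)-5-[4-(benzyloxy)-3-methoxyphenyl]-7,7-dibromo-3,4-dimethylhept-6-enoate | BrC(Br)=C[C@@H](c1ccc(OCc2ccccc2)c(OC)c1)[C@H](C)[C@H](C)CC(=O)OC
F9 | step 10 | (3R,4R,5S)-5-[4-(benzyloxy)-3-methoxyphenyl]-7,7-dibromo-3,4-dimethylhept-6-enoic acid | BrC(Br)=C[C@@H](c1ccc(OCc2ccccc2)c(OC)c1)[C@H](C)[C@H](C)CC(=O)O
F10 | step 10 | (3R,4R,5S)-5-[4-(benzyloxy)-3-methoxyphenyl]-3,4-dimethylhept-6-ynoic acid | C#C[C@@H](c1ccc(OCc2ccccc2)c(OC)c1)[C@H](C)[C@H](C)CC(=O)O
F11 | step 10 | N-acylimidazole of F10 | C#C[C@@H](c1ccc(OCc2ccccc2)c(OC)c1)[C@H](C)[C@H](C)CC(=O)n1ccnc1
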